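Each quinone ring is numbered C1(=O) next to the inter-ring bond, C2 (inter-ring carbon), C3 (arylethyl), C4(=O), C5(OH), C6(CH3). The feature exploited is that the eight-carbon path CH3–C6–C1–C2–C2'–C1'–C6'–CH3 through rings A and B is oct-4-yne-3,6-dione, and each C3–C4–C5 arc is an α-keto ester. The plan therefore cuts C2–C3 and C5–C6 in both rings. In one operation two keto ester enolates add to the two alkyne carbons. Two Claisen closures then deliver both rings as benzene-1,2,4-triols, so the hindered central bond never has to be formed. The precursors are the symmetrical ynedione and two equivalents of ethyl 5-(2-methoxyphenyl)-2-oxopentanoate; one mild oxidation finishes the synthesis.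

Key step: step 4

Remark (stereochemistry): the target has no stereocentre and its SMILES fixes no sense for the hindered C2–C2' axis, so the axis is taken as racemic.

Remark (carbon count): ring carbon C3 comes from the keto ester chain, so three CH2 groups must lie between arene and ketone, and the keto ester is built from the 3-arylpropyl bromide. The two-carbon homologue, 2-(2-methoxyphenyl)ethyl bromide, would end in a 2-oxobutanoate and place a 2-methoxybenzyl group on C3.

Step 1
Reactants: 1 acetylene; 2 propanal (2 equiv)
Product: 4 oct-4-yne-3,6-diol, via acetylene bis-Grignard reagent 3 (not isolated)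
Conditions: EtMgBr (2.1 equiv), THF/Et2O, 1 (1 equiv, titrated THF solution), 0 → 40 °C; then 2 (2.2 equiv), 0 °C → rt; sat. aq NH4Cl
Reagents that add atoms: none
Why: Double deprotonation of acetylene gives the bis-Grignard reagent, whose two-directional Grignard 1,2-addition to propanal should give the diol as a meso/dl mixture, which does not matter because both carbinol centres become ketones in step 2.

Step 2
Reactants: 4 oct-4-yne-3,6-diol
Product: 5 oct-4-yne-3,6-dione
Conditions: Dess–Martin periodinane (2.4 equiv), CH2Cl2, 0 °C → rt; dilute with pentane, filter through SiO2, concentrate cold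
Reagents that add atoms: none
Why: Dess–Martin oxidation turns secondary propargylic alcohols into ynones under neutral, anhydrous conditions, and the non-aqueous work-up keeps nucleophiles away from the strongly electrophilic ynedione.

Step 3
Reactants: 6 1-(3-bromopropyl)-2-methoxybenzene; 7 diethyl oxalate
Product: 9 ethyl 5-(2-methoxyphenyl)-2-oxopentanoate, via arylpropyl Grignard reagent 8 (not isolated)
Conditions: Mg turnings, THF, 35 °C; cannulate into 7 (2 equiv), THF/Et2O, −78 °C; 1 M HCl at −78 → 0 °C
Reagents that add atoms: none
Why: Acylation of a Grignard reagent with diethyl oxalate is the standard α-keto ester synthesis, and inverse addition at −78 °C into excess oxalate should stop it after one substitution, the three-carbon chain of 6 supplying the two side-chain CH2 groups and the future ring carbon C3.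

Step 4
Reactants: 5 oct-4-yne-3,6-dione; 9 ethyl 5-(2-methoxyphenyl)-2-oxopentanoate (2 equiv)
Product: 13 6,6'-bis[2-(2-methoxyphenyl)ethyl]-3,3'-dimethylbiphenyl-2,2',4,4',5,5'-hexol, via enedione mono-adduct 10 (not isolated), via tetraketone bis-adduct 11 (not isolated), via bis-trione 12 (not isolated)
Conditions: 9 (2.2 equiv), DBU (0.3 equiv), THF, −40 °C, slow addition of 5, then rt; cannulate into KOtBu (8 equiv), THF, −40 °C → rt, argon; degassed 2 M HCl; crude product kept under argon
Reagents that add atoms: none
Why: Proposed new method: DBU enolises only the activated C3–H of 9; this enolate adds to alkyne carbon C2 of 5 and protonation of the allenolate gives enedione 10, whose unsubstituted alkene carbon C2' is still β to the C1 carbonyl and is the less hindered terminus, so a second enolate adds there and gives 11 with C2–C3 and C2'–C3' made and the C2–C2' bond inherited from the alkyne. Excess KOtBu then removes both C3–H first, which turns each C4 ketone into its enolate, and reversibly a C6–H, and each C6 enolate attacks the ester carbon C5 with loss of ethoxide, a 6-exo-trig Claisen closure for ring A (C6 to C5) and the same mode for ring B (C6' to C5'). Bis-trione 12 is the keto tautomer of 13, so its deprotonation to two aromatic triolates is the only irreversible exit, while retro-Michael cleavage and the aldol additions of C6 to C4, C1' or C4' stay reversible below room temperature as long as no dehydration sets in. The closest known reaction types are base- or metal-catalysed conjugate additions of enolisable α-keto esters to nitroalkenes and ynones, vicinal double additions of nucleophiles to acetylenedicarbonyl compounds, and the alkoxide-induced cyclisation of ketone–oxalate Claisen products to cyclic 1,2,4-triones. The four stereocentres of 11 (C2, C3, C2', C3') form without control and are all erased on aromatisation, and the hindered C2–C2' axis results as a racemate, so no stereocontrol element is needed. The step needs order selectivity (both Michael additions before any closure), secured because an amidine cannot enolise the plain ethyl ketone at C6, and site selectivity (C5 over C4), secured by the prior C3=C4 enolisation together with tBuOH-mediated proton exchange that lets this enolate adopt the geometry with C2 and C5 cis.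

Step 5
Reactants: 13 6,6'-bis[2-(2-methoxyphenyl)ethyl]-3,3'-dimethylbiphenyl-2,2',4,4',5,5'-hexol
Product: 14 4,4'-dihydroxy-2,2'-bis[2-(2-methoxyphenyl)ethyl]-5,5'-dimethyl-[1,1'-bi(cyclohexa-1,4-diene)]-3,3',6,6'-tetrone (target)
Conditions: FeCl3 (4.5 equiv), EtOH/H2O, 0 °C → rt
Reagents that add atoms: none
Why: FeCl3 oxidation of hydroquinones to quinones is the usual end of hydroxyquinone syntheses from benzene-1,2,4-triols, and since only C1–OH and C4–OH are para to each other in each ring, only the 1,4-quinone with C5–OH retained can form, while the anisole rings are untouched and the C3 substituents leave no ring C–H for closure to a dibenzofuran.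

Compound list
1 | acetylene | C#C | starting material
2 | propanal | CCC=O | starting material
3 | ethyne-1,2-diylbis(magnesium bromide), not isolated | Br[Mg]C#C[Mg]Br | intermediate
4 | oct-4-yne-3,6-diol (meso/dl mixture) | CCC(O)C#CC(O)CC | intermediate
5 | oct-4-yne-3,6-dione | CCC(=O)C#CC(=O)CC | intermediate
6 | 1-(3-bromopropyl)-2-methoxybenzene | COc1ccccc1CCCBr | starting material
7 | diethyl oxalate | CCOC(=O)C(=O)OCC | starting material
8 | [3-(2-methoxyphenyl)propyl]magnesium bromide, not isolated | COc1ccccc1CCC[Mg]Br | intermediate
9 | ethyl 5-(2-methoxyphenyl)-2-oxopentanoate | CCOC(=O)C(=O)CCCc1ccccc1OC | intermediate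
10 | ethyl 3-[2-(2-methoxyphenyl)ethyl]-2,6-dioxo-4-propanoyloct-4-enoate (racemic, E/Z mixture), not isolated | CCOC(=O)C(=O)C(CCc1ccccc1OC)C(C(=O)CC)=CC(=O)CC | intermediate
11 | diethyl 3,6-bis[2-(2-methoxyphenyl)ethyl]-2,7-dioxo-4,5-dipropanoyloctanedioate (diastereomer mixture), not isolated | CCOC(=O)C(=O)C(CCc1ccccc1OC)C(C(=O)CC)C(C(=O)CC)C(CCc1ccccc1OC)C(=O)C(=O)OCC | intermediate
12 | 6,6'-bis[2-(2-methoxyphenyl)ethyl]-3,3'-dimethyl-[1,1'-bi(cyclohexane)]-2,2',4,4',5,5'-hexone (diastereomer mixture), not isolated | CC1C(=O)C(C2C(CCc3ccccc3OC)C(=O)C(=O)C(C)C2=O)C(CCc2ccccc2OC)C(=O)C1=O | intermediate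
13 | 6,6'-bis[2-(2-methoxyphenyl)ethyl]-3,3'-dimethylbiphenyl-2,2',4,4',5,5'-hexol (racemic axis) | Cc1c(O)c(-c2c(CCc3ccccc3OC)c(O)c(O)c(C)c2O)c(CCc2ccccc2OC)c(O)c1O | intermediate
14 | 4,4'-dihydroxy-2,2'-bis[2-(2-methoxyphenyl)ethyl]-5,5'-dimethyl-[1,1'-bi(cyclohexa-1,4-diene)]-3,3',6,6'-tetrone | COc1ccccc1CCC1=C(C2=C(CCc3ccccc3OC)C(=O)C(O)=C(C)C2=O)C(=O)C(C)=C(O)C1=O | target

Total step count: 5. Longest linear sequence: 4 (steps 1, 2, 4, 5); the keto ester branch (step 3) joins at step 4.

Steps most likely to fail

Risk 1, step 4. Several processes could defeat the cascade:
- The sequence may stall after the first addition, because the mono-adduct is drained as its cross-conjugated dienolate or by alkene migration into conjugation with C4.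
- The second addition may be refused on steric grounds.
- Self-aldolisation of the keto ester may compete.
- Five-ring aldol addition followed by dehydration may outrun the Claisen closure.

The fallback uses known chemistry, sets out from 9 and comes back at 13, and makes the biaryl bond last instead of carrying it in from the alkyne. Silylation of 9 (TMSOTf, Et3N, CH2Cl2, 0 °C) would give the silyl enol ether ethyl (Z)-5-(2-methoxyphenyl)-2-(trimethylsilyloxy)pent-2-enoate F1. Its SnCl4-promoted Mukaiyama–Michael addition to 2-nitrobut-1-ene with hydrolytic Nef work-up is the standard passage from silyl enol ethers to 1,4-diketones, and would give ethyl 3-[2-(2-methoxyphenyl)ethyl]-2,5-dioxoheptanoate F2. NaOEt in EtOH under argon would close C6 onto C5 (Claisen condensation) and aromatise to 6-[2-(2-methoxyphenyl)ethyl]-3-methylbenzene-1,2,4-triol F3, in which C2 is the only free ring position. Limited aerobic oxidation in aqueous methanol would then join two molecules of F3 at C2 and deliver 13. This oxidative dimerisation is known for benzene-1,2,4-triol itself, at the position para to its 2-OH. Any material oxidised further is already 14.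

Risk 2, step 2. The oxidation may stall at the hydroxy-ynone stage as the alkyne becomes electron-poor. The volatile, strongly electrophilic product may also be lost through hydration, addition of acetic acid or oligomerisation on concentration.

The fallback sets out from bis-Grignard reagent 3 (made from 1 as in step 1) and comes back at 5, bypassing 4 and every oxidation. Both termini of 3 would be acylated with N-methoxy-N-methylpropanamide (2.1 equiv, THF, 0 °C → rt; Weinreb ketone synthesis). This would give the doubly chelated adduct bis(bromomagnesium) 3,6-bis[methoxy(methyl)amino]oct-4-yne-3,6-diolate F4, so that no ynone is exposed to the organometallic. Inverse quench into cold aq HCl would release 5 and keep the liberated amine protonated, so that it cannot add to the triple bond.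

Risk 3, step 3. The Grignard reagent may over-add to the newly formed keto group, and Wurtz-type homocoupling may occur during magnesium insertion.

The fallback sets out from 6 and comes back at 9 by acyl-anion umpolung (Corey–Seebach type) instead of organometallic acylation. Ethyl 1,3-dithiane-2-carboxylate would be deprotonated (NaH, DMF/toluene, 0 °C) and alkylated with 6 to give ethyl 2-[3-(2-methoxyphenyl)propyl]-1,3-dithiane-2-carboxylate F5. Alkylative hydrolysis (MeI, CaCO3, aq MeCN) spares the electron-rich arene and would unmask the ketone of 9.

Further compounds
F1 | step 4 | ethyl (Z)-5-(2-methoxyphenyl)-2-(trimethylsilyloxy)pent-2-enoate | CCOC(=O)/C(O[Si](C)(C)C)=C/CCc1ccccc1OC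
F2 | step 4 | ethyl 3-[2-(2-methoxyphenyl)ethyl]-2,5-dioxoheptanoate (racemic) | CCOC(=O)C(=O)C(CCc1ccccc1OC)CC(=O)CC
F3 | step 4 | 6-[2-(2-methoxyphenyl)ethyl]-3-methylbenzene-1,2,4-triol | Cc1c(O)cc(CCc2ccccc2OC)c(O)c1O
F4 | step 2 | bis(bromomagnesium) 3,6-bis[methoxy(methyl)amino]oct-4-yne-3,6-diolate | CCC(O[Mg]Br)(N(C)OC)C#CC(CC)(O[Mg]Br)N(C)OC
F5 | step 3 | ethyl 2-[3-(2-methoxyphenyl)propyl]-1,3-dithiane-2-carboxylate | CCOC(=O)C1(CCCc2ccccc2OC)SCCCS1
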